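Everything rests on opening the imidazole at N3–C2. The N3–C4–C5 segment of that ring, with the benzylic carbon on C5, is carried as N2–C3–C4–C5 of an isoxazole ring, so the future CH2 enters as an aryl ketone carbon. In one operation zerovalent molybdenum breaks the isoxazole N–O bond, and the freed enamine nitrogen condenses with a formyl carbon already attached to the C4 nitrogen, exchanging one azole for the other. The precursor is a 3-(4-methoxybenzyl)-5-[4-(benzyloxy)phenyl]isoxazole with NHCHO at C4, built regioselectively from a nitrile oxide and an α-nitroketone enolate. Acidic hydrogenolysis and phenol sulfation complete the target.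

Key step: step 6

Assumption: the target has no stereocentre, its 1H/3H imidazole tautomers count as one compound, and the hydrogen sulfate as drawn should be handled as the inner salt (imidazolium aryl sulfate) of the same composition.

Step 1
Reactants: 1 4-methoxyphenylacetaldehyde
Product: 2 4-methoxyphenylacetaldehyde oxime (E/Z mixture)
Conditions: NH2OH·HCl, NaOAc, EtOH/H2O, rt
Reagents that add atoms: hydroxylamine hydrochloride, Cl.NO
Why: Oxime condensation of an unhindered aldehyde at buffered pH is fast at room temperature, which limits self-aldol loss of the enolisable aldehyde, and both oxime isomers lead to the same chloride later.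

Step 2
Reactants: 3 4-(benzyloxy)benzoic acid; 4 nitromethane
Product: 6 1-[4-(benzyloxy)phenyl]-2-nitroethanone, via acyl imidazolide 5 (not isolated)
Conditions: CDI, THF, rt; then MeNO2, KOtBu (2 equiv), THF, 0 °C to 60 °C; aq. HCl
Reagents that add atoms: none
Why: C-acylation of the nitromethane anion by an acyl imidazolide is the standard entry to α-nitroketones, the second equivalent of base storing the product as its stabilised anion so that double acylation is avoided and the benzyl ether stays inert.

Step 3
Reactants: 2 4-methoxyphenylacetaldehyde oxime; 6 1-[4-(benzyloxy)phenyl]-2-nitroethanone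
Product: 9 5-[4-(benzyloxy)phenyl]-3-(4-methoxybenzyl)-4-nitroisoxazole, via hydroximoyl chloride 7 (not isolated), via nitrile oxide 8 (not isolated)
Conditions: NCS (1.0 equiv), DMF, 0 °C to rt; then slow addition to 6, NaOEt (1 equiv), EtOH, 0 °C to rt
Reagents that add atoms: none
Why: Oxime chlorination and 1,3-dehydrochlorination give the nitrile oxide, whose carbon is attacked by the nitro-bearing enolate carbon of 6 before the oximate oxygen closes onto the aryl ketone and water is lost (nitrile oxide–active methylene cyclocondensation, known for α-nitroketones), so the polarity of the partners places benzyl at C3, nitro at C4 and aryl at C5.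

Step 4
Reactants: 9 5-[4-(benzyloxy)phenyl]-3-(4-methoxybenzyl)-4-nitroisoxazole
Product: 10 5-[4-(benzyloxy)phenyl]-3-(4-methoxybenzyl)isoxazol-4-amine
Conditions: SnCl2·2H2O, conc. HCl, EtOH, 50 °C
Reagents that add atoms: none
Why: Nitro reduction with divalent tin in acid is the classical route to 4-aminoisoxazoles and spares the N–O bond and the benzyl ether, both of which catalytic hydrogenation would endanger.

Step 5
Reactants: 10 5-[4-(benzyloxy)phenyl]-3-(4-methoxybenzyl)isoxazol-4-amine
Product: 11 N-[5-[4-(benzyloxy)phenyl]-3-(4-methoxybenzyl)isoxazol-4-yl]formamide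
Conditions: HCO2H, Ac2O, 55 °C; then 10, THF, 0 °C to rt
Reagents that add atoms: acetic formic anhydride, CC(=O)OC=O
Why: N-formylation with the mixed anhydride, which transfers only its more electrophilic formyl group, is reactive enough for this weakly nucleophilic amine flanked by two substituents.

Step 6
Reactants: 11 N-[5-[4-(benzyloxy)phenyl]-3-(4-methoxybenzyl)isoxazol-4-yl]formamide
Product: 15 [4-(benzyloxy)phenyl][4-(4-methoxybenzyl)-1H-imidazol-5-yl]methanone, via E-enaminoketone 12 (not isolated), via Z-enaminoketone 13 (not isolated), via carbinolamine 14 (not isolated)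
Conditions: Mo(CO)6 (1 equiv), MeCN/H2O, 80 °C; Celite filtration, concentration; then NaOH (20 mol %), EtOH, 78 °C
Reagents that add atoms: none
Why: Mo(CO)6 binds the isoxazole nitrogen and inserts into the weak N–O bond, and water hydrolyses the resulting molybdenum nitrenoid to primary enaminoketone 12; this is the known Mo(CO)6-mediated reductive opening of isoxazoles and touches neither the benzyl ether nor the ketone. The ring hands on the E geometry, with NH2 hydrogen-bonded to the carbonyl and trans to the formamide nitrogen, so closure must wait for rotation about the push–pull C=C bond (through the iminium-enolate form or the imine tautomer) to Z isomer 13, which heat and catalytic base provide. In 13 the enamine nitrogen adds to the formyl carbon in a 5-exo-trig closure that forms N3–C2 and gives carbinolamine 14, and loss of water then delivers aromatic imidazole 15 irreversibly, the known conversion of 4-acylaminoisoxazoles into 4(5)-acylimidazoles. No stereocentre remains, because the carbinolamine carbon of 14 becomes the sp2 carbon C2. The selectivity needed is ring closure ahead of enaminone hydrolysis, deformylation and acid-type oxazole formation. It is secured by the vinylogous-amide stability of 12, by formyl being the most electrophilic acyl group available, by removing most of the water before the base stage and by working in base, not in acid.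

Step 7
Reactants: 15 [4-(benzyloxy)phenyl][4-(4-methoxybenzyl)-1H-imidazol-5-yl]methanone
Product: 18 4-{[4-(4-methoxybenzyl)-1H-imidazol-5-yl]methyl}phenol, via phenolic ketone 16 (not isolated), via carbinol 17 (not isolated)
Conditions: H2 (4 bar), 10% Pd/C, AcOH/2 M aq. HCl, 60 °C
Reagents that add atoms: none
Why: In this acidic catalytic hydrogenolysis the benzyl ether falls first, the ketone is reduced to carbinol 17 and its doubly benzylic C–O bond, activated by the para-hydroxyphenyl ring, is cleaved as is known for aryl imidazolyl ketones and carbinols, while protonation keeps the imidazole from poisoning the catalyst and the transient stereocentre of 17 vanishes.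

Step 8
Reactants: 18 4-{[4-(4-methoxybenzyl)-1H-imidazol-5-yl]methyl}phenol
Product: 19 4-{[5-(4-methoxybenzyl)-1H-imidazol-4-yl]methyl}phenyl hydrogen sulfate (melanocin F)
Conditions: SO3·pyridine (2 equiv), pyridine, rt; H2O, pH 5; C18 chromatography
Reagents that add atoms: sulfur trioxide–pyridine complex, O=S(=O)([O-])[n+]1ccccc1
Why: O-sulfation of a phenol with SO3·pyridine is standard, sulfonation at an imidazole nitrogen is reversible and is undone by water in the work-up, the methyl ether and the arene rings are inert, and the product should separate as its inner salt near pH 5.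

Compound list
1 | 4-methoxyphenylacetaldehyde | COc1ccc(CC=O)cc1 | starting material
2 | 4-methoxyphenylacetaldehyde oxime (E/Z mixture) | COc1ccc(CC=NO)cc1 | intermediate
3 | 4-(benzyloxy)benzoic acid | O=C(O)c1ccc(OCc2ccccc2)cc1 | starting material
4 | nitromethane | C[N+](=O)[O-] | starting material
5 | [4-(benzyloxy)phenyl](1H-imidazol-1-yl)methanone | O=C(c1ccc(OCc2ccccc2)cc1)n1ccnc1 | intermediate
6 | 1-[4-(benzyloxy)phenyl]-2-nitroethanone | O=C(C[N+](=O)[O-])c1ccc(OCc2ccccc2)cc1 | intermediate
7 | (Z)-N-hydroxy-2-(4-methoxyphenyl)acetimidoyl chloride | COc1ccc(C/C(Cl)=N/O)cc1 | intermediate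
8 | (4-methoxyphenyl)acetonitrile oxide | COc1ccc(CC#[N+][O-])cc1 | intermediate
9 | 5-[4-(benzyloxy)phenyl]-3-(4-methoxybenzyl)-4-nitroisoxazole | COc1ccc(Cc2noc(-c3ccc(OCc4ccccc4)cc3)c2[N+](=O)[O-])cc1 | intermediate
10 | 5-[4-(benzyloxy)phenyl]-3-(4-methoxybenzyl)isoxazol-4-amine | COc1ccc(Cc2noc(-c3ccc(OCc4ccccc4)cc3)c2N)cc1 | intermediate
11 | N-[5-[4-(benzyloxy)phenyl]-3-(4-methoxybenzyl)isoxazol-4-yl]formamide | COc1ccc(Cc2noc(-c3ccc(OCc4ccccc4)cc3)c2NC=O)cc1 | intermediate
12 | N-[(2E)-3-amino-1-[4-(benzyloxy)phenyl]-4-(4-methoxyphenyl)-1-oxobut-2-en-2-yl]formamide (NH2 cis to the ketone, trans to NHCHO) | COc1ccc(C/C(N)=C(\NC=O)C(=O)c2ccc(OCc3ccccc3)cc2)cc1 | intermediate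
13 | N-[(2Z)-3-amino-1-[4-(benzyloxy)phenyl]-4-(4-methoxyphenyl)-1-oxobut-2-en-2-yl]formamide (NH2 cis to NHCHO) | COc1ccc(C/C(N)=C(/NC=O)C(=O)c2ccc(OCc3ccccc3)cc2)cc1 | intermediate
14 | [4-(benzyloxy)phenyl][2-hydroxy-5-(4-methoxybenzyl)-2,3-dihydro-1H-imidazol-4-yl]methanone (racemic, transient) | COc1ccc(CC2=C(C(=O)c3ccc(OCc4ccccc4)cc3)NC(O)N2)cc1 | intermediate
15 | [4-(benzyloxy)phenyl][4-(4-methoxybenzyl)-1H-imidazol-5-yl]methanone | COc1ccc(Cc2nc[nH]c2C(=O)c2ccc(OCc3ccccc3)cc2)cc1 | intermediate
16 | (4-hydroxyphenyl)[4-(4-methoxybenzyl)-1H-imidazol-5-yl]methanone | COc1ccc(Cc2nc[nH]c2C(=O)c2ccc(O)cc2)cc1 | intermediate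
17 | 4-{hydroxy[4-(4-methoxybenzyl)-1H-imidazol-5-yl]methyl}phenol (racemic, transient) | COc1ccc(Cc2nc[nH]c2C(O)c2ccc(O)cc2)cc1 | intermediate
18 | 4-{[4-(4-methoxybenzyl)-1H-imidazol-5-yl]methyl}phenol | COc1ccc(Cc2nc[nH]c2Cc2ccc(O)cc2)cc1 | intermediate
19 | 4-{[5-(4-methoxybenzyl)-1H-imidazol-4-yl]methyl}phenyl hydrogen sulfate (melanocin F) | COc1ccc(Cc2[nH]cnc2Cc2ccc(OS(=O)(=O)O)cc2)cc1 | target

Total step count: 8. Longest linear sequence: 7 steps (1 → 2 → 9 → 10 → 11 → 15 → 18 → 19; the branch from 3 through 6 is equally long).

Steps most likely to fail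

Step 6. The turn of the enaminone double bond from E to Z may be slower than attack of water on the enaminone or loss of the formyl group, so that ring closure is starved. Molybdenum residues may also hold back the basic product. The fallback sets out from amine 10 and rejoins the route at 15, and it no longer stores the C2 carbon in the precursor. Amine 10 is opened with Mo(CO)6 in wet MeCN to the push–pull ene-diamine (E)-2,3-diamino-1-[4-(benzyloxy)phenyl]-4-(4-methoxyphenyl)but-2-en-1-one F1. After drying, this is heated at once with triethyl orthoformate and catalytic TsOH. Either nitrogen can form the imidate first and acid speeds the bond rotation. No water is present and there is no formyl group to lose. Condensation of an acceptor-substituted ene-1,2-diamine with an orthoester is an established imidazole synthesis.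

Step 3. Dimerisation of the nitrile oxide may outrun C-attack by the weakly nucleophilic, nitro-stabilised enolate, and ethoxide may cleave the nitroketone in a retro-Claisen sense. The fallback sets out from 5 and 7 and rejoins at 10, bringing in the C4 nitrogen by rearrangement of a carboxyl group.
- Acyl imidazolide 5 is treated with potassium ethyl malonate, MgCl2 and Et3N in MeCN. Decarboxylation then gives ethyl 3-[4-(benzyloxy)phenyl]-3-oxopropanoate F2.
- The sodium enolate of this ester is much more nucleophilic than that of 6. It takes up nitrile oxide 8, released from 7, to give ethyl 5-[4-(benzyloxy)phenyl]-3-(4-methoxybenzyl)isoxazole-4-carboxylate F3.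
- NaOH in aqueous EtOH/THF gives 5-[4-(benzyloxy)phenyl]-3-(4-methoxybenzyl)isoxazole-4-carboxylic acid F4.
- DPPA, Et3N and tBuOH at 85 °C carry this through the acyl azide F5 and, by Curtius rearrangement, the isoxazol-4-yl isocyanate F6 to tert-butyl N-[5-[4-(benzyloxy)phenyl]-3-(4-methoxybenzyl)isoxazol-4-yl]carbamate F7.
- TFA in CH2Cl2 releases 10.

Step 7. The reduction may stall at the ketone or alcohol stage, because the carbonyl group is deactivated by conjugation with the imidazole and the para-oxygenated ring, or because the catalyst is slowly poisoned. The fallback sets out from 15 and rejoins at 18, replacing surface hydrogenolysis by hydride chemistry. NaBH4 in hot EtOH gives racemic [4-(benzyloxy)phenyl][4-(4-methoxybenzyl)-1H-imidazol-5-yl]methanol F8. Ionic hydrogenation with Et3SiH in TFA/CH2Cl2 then proceeds through the para-alkoxybenzyl cation to 5-[4-(benzyloxy)benzyl]-4-(4-methoxybenzyl)-1H-imidazole F9. Neutral hydrogenolysis (H2, 10% Pd/C, MeOH, rt) removes the benzyl ether.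

Further compounds
F1 | step 6 | (E)-2,3-diamino-1-[4-(benzyloxy)phenyl]-4-(4-methoxyphenyl)but-2-en-1-one | COc1ccc(C/C(N)=C(\N)C(=O)c2ccc(OCc3ccccc3)cc2)cc1
F2 | step 3 | ethyl 3-[4-(benzyloxy)phenyl]-3-oxopropanoate | CCOC(=O)CC(=O)c1ccc(OCc2ccccc2)cc1
F3 | step 3 | ethyl 5-[4-(benzyloxy)phenyl]-3-(4-methoxybenzyl)isoxazole-4-carboxylate | CCOC(=O)c1c(Cc2ccc(OC)cc2)noc1-c1ccc(OCc2ccccc2)cc1
F4 | step 3 | 5-[4-(benzyloxy)phenyl]-3-(4-methoxybenzyl)isoxazole-4-carboxylic acid | COc1ccc(Cc2noc(-c3ccc(OCc4ccccc4)cc3)c2C(=O)O)cc1
F5 | step 3 | 5-[4-(benzyloxy)phenyl]-3-(4-methoxybenzyl)isoxazole-4-carbonyl azide | COc1ccc(Cc2noc(-c3ccc(OCc4ccccc4)cc3)c2C(=O)N=[N+]=[N-])cc1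
F6 | step 3 | 5-[4-(benzyloxy)phenyl]-4-isocyanato-3-(4-methoxybenzyl)isoxazole | COc1ccc(Cc2noc(-c3ccc(OCc4ccccc4)cc3)c2N=C=O)cc1
F7 | step 3 | tert-butyl N-[5-[4-(benzyloxy)phenyl]-3-(4-methoxybenzyl)isoxazol-4-yl]carbamate | COc1ccc(Cc2noc(-c3ccc(OCc4ccccc4)cc3)c2NC(=O)OC(C)(C)C)cc1
F8 | step 7 | [4-(benzyloxy)phenyl][4-(4-methoxybenzyl)-1H-imidazol-5-yl]methanol (racemic) | COc1ccc(Cc2nc[nH]c2C(O)c2ccc(OCc3ccccc3)cc2)cc1
F9 | step 7 | 5-[4-(benzyloxy)benzyl]-4-(4-methoxybenzyl)-1H-imidazole | COc1ccc(Cc2nc[nH]c2Cc2ccc(OCc3ccccc3)cc2)cc1
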